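I had no rate constants, so I worked from what the flat runs gave. Starting material and activator give ring in closed flasks, and I had to rank the flasks below at one charge.

| setting | alder | oak | south-west | south | south-east | east |
|---|---|---|---|---|---|---|
| starting material | 0.15 M | 0.22 M | 0.30 M | 0.30 M | 0.30 M | 0.30 M |
| activator | 0.33 M | 0.33 M | 0.330 M | 0.330 M | 0.330 M | 0.330 M |
| temperature | 0 °C | 35 °C | 45 °C | 5 °C | 25 °C | 65 °C |
| remark | run made earlier | run made earlier |  |  |  |  |
| time |  |  | 15 d | 15 d | 15 d | 15 d |

- alder (time / d: ring / %): 25.0: 9.7; 50.0: 9.4; 80.0: 9.6; 100: 9.5; 120: 9.2; 150: 9.5; 200: 9.4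
- oak (time / d: ring / %): 4.00: 24.4; 8.00: 24.6; 12.0: 24.3; 15.0: 24.6; 20.0: 24.9; 25.0: 24.9; 30.0: 24.8

(each reading ± 0.3 percentage points)

1. the best flask by amount of ring, in percent of the starting material charged; "all alike" if 1.5 percentage points covers them all (south-west / south / south-east / east / all alike)
2. amount of ring at the end, in percent of the starting material charged, south-west
3. amount of ring at the end, in percent of the starting material charged, south
4. amount of ring at the end, in percent of the starting material charged, south-east
5. amount of ring at the end, in percent of the starting material charged, east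



Both runs stood flat within a scatter of 0.3 percentage points. At its last reading the alder run held 0.0141 M of ring and the oak run 0.0546 M. That is my ring level L, the plateau percent times the charge of starting material, which is the ring concentration on the plateau. If L held when the charge changed, the percent at 0.30 M was L over that charge: 4.70% at 0 °C and 18.2% at 35 °C. So I expected south and south-east between those two, and more ring with more heat.

The forecast named east, with 25% for south-west, 5.9% for south, 12.7% for south-east and 45% for east. Its ground was this: “I read them as equilibrium rather than kinetic yields”. Its south and south-east values sat inside my bracket. I had no reading near the temperature of east.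

The flasks gave 23.1% in south-west, 6.64% in south, 13.9% in south-east and 32.6% in east. So east was best, with the limiting reagent, starting material, at 0% there.

    starting material + activator → activated form (k = 0.102 M⁻¹ h⁻¹, Ea = 67.0 kJ mol⁻¹)
    activated form ⇌ ring (K = 1.23, k = 0.0393 h⁻¹, Ea = 93.0 kJ mol⁻¹, ΔH = 22.0 kJ mol⁻¹)
    starting material + activated form → open dimer (k = 0.259 M⁻¹ h⁻¹, Ea = 74.0 kJ mol⁻¹)
    ring ⇌ isomer of the product (K = 2.14, k = 0.0815 h⁻¹, Ea = 91.0 kJ mol⁻¹, ΔH = −51.0 kJ mol⁻¹)
    activator ⇌ dormant form (K = 2.50, k = 0.0147 h⁻¹, Ea = 94.0 kJ mol⁻¹, ΔH = −19.0 kJ mol⁻¹)
    (constants at 5 °C)

The level L of east was 0.0979 M, which is 1.79 times that of oak, whereas oak stood at 3.87 times alder. Part of the reason in east was the path from starting material and activated form to open dimer, acting together with the backward run from ring to activated form. East gave 32.6% as it stood, 83.8% with that path taken away and 68.7% with that backward run taken away. For the alder run charged at 0.30 M, L gave 4.70%, and that flask gave 5.18%.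

The readings come from a simulation from invented constants, noise included.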